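Read each run not by its yield but by the negative logarithm of the fraction of substrate left, and ask what a doubling of time does to that number: a pseudo-first-order run, whose catalyst keeps working unchanged, simply doubles it.

all flasks: enzyme 0.01 mol%; added ligand 27 µM

| flask | substrate | remark | time |
|---|---|---|---|
| blue | 0.061 M | run made earlier |  |
| ochre | 0.26 M | run made earlier |  |
| red | 0.72 M | run made earlier |  |
| west | 0.060 M |  | 8.0 d |
| north-west | 0.12 M |  | 8.0 d |
| east | 0.25 M |  | 8.0 d |
| north-east | 0.50 M |  | 8.0 d |
| north | 1.0 M |  | 8.0 d |

| run | time / d | target / % |
|---|---|---|
| blue | 0.333 | 5.5 |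
| blue | 1.04 | 15.0 |
| blue | 1.67 | 24.4 |
| blue | 3.00 | 39.6 |
| blue | 4.00 | 47.3 |
| ochre | 0.333 | 3.8 |
| ochre | 0.625 | 4.9 |
| ochre | 1.04 | 9.8 |
| ochre | 2.00 | 11.9 |
| ochre | 4.00 | 19.3 |
| red | 0.833 | 0.8 |
| red | 1.67 | 2.3 |
| red | 2.50 | 2.6 |
| red | 3.00 | 2.5 |
| red | 4.00 | 6.1 |

(readings scatter by 1 percentage point)

- "hardly changes" means that all values lie within two and a half points (for a concentration: within two and a half percent of the largest)

- [target] at the end for west, north-west, east, north-east, north, in this order
- the shape of the row from first to last (falls, then rises / rises, then falls / falls all the way / rises all the way / hardly changes)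

Between 1.04 d and 4.00 d, scaled to one doubling, the ochre run gives 1.46 for the doubling gain, the factor by which that logarithm grows when time doubles. Over the same stretch the blue run gives 2.03, so ochre's gain is lower, though each figure rests on two readings with a scatter of 1 percentage point.

We therefore reach 8.0 d by two ways from the reading at 4.00 d: straight doubling, which squares the fraction left, and the run's own gain used as the power. For west, reckoned from blue, the ways give 0.0433 M and 0.0436 M, but both start from the same reading and blue's gain of 2.03 stands close to 2, so their closeness is no check, and the west figure remains an estimate that assumes blue's gain lasts to 8.0 d. For east, reckoned from ochre, they part, at 0.0872 M and 0.0671 M. The ochre run still holds 80.7% of its substrate at 4.00 d, and the logarithm already discounts what has been used, so straight doubling is the way that cheats, and we commit to the lower east figure. The [target] standing at 4.00 d goes 0.0289 M, 0.0502 M, 0.0439 M along blue, ochre and red, so we expect the row to rise and then fall.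

The forecast gives 0.043 M, 0.075 M, 0.095 M, 0.095 M and 0.06 M, with the shape rises, then falls, its figures including “slight relief as substrate is consumed”. It shares our west figure, but its east figure stands above ours.

The flasks give 0.0400 M, 0.0744 M, 0.0751 M, 0.0508 M and 0.0310 M, with the shape rises, then falls, turning at 0.17 M.

    2 enzyme → spent catalyst (k = 2200 /M/h)
    enzyme + added ligand ⇌ idle complex, settled at all times (K = 30000 /M)
    substrate + enzyme → target + enzyme, rate k3*[substrate]*[enzyme]/(1 + ([substrate]/Km3) + ([substrate]/Ksi3)^2) (0.170 M, 0.0800 M, k = 4100 /M/h)

From simulated [target] between 4.00 d and 8.00 d, the west flask has a doubling gain of 1.78, below blue's 2.03, the east flask has 1.50, near ochre's 1.46, and the north flask has 1.25, lower still. Part of north's low [target] comes from enzyme pairing off into spent catalyst, which stands at 94.1% by 4.00 d, acting together with the squared substrate term in the rate. Without that loss of enzyme, the north flask ends at 0.517 M instead of 0.0310 M.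

(All runs stem from a simulated flask on assumed constants; scatter was added.)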